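The O1–C2 bond of the dihydrofuran ring is the disconnection on which everything rests. The feature exploited is that C2 is the benzylic carbon of the 3,4-dimethoxyphenyl ring, the most easily oxidised arene present, and lies within five-ring reach of the C7a hydroxyl. Anodic removal of two electrons and the C2 hydrogen should therefore let that oxygen close the five-membered ring and fix C2 trans to the C3 arm in a single operation. The substrate is an open-chain (S)-2,3-diarylpropyl silyl ether whose stereocentre comes from an Evans benzylation. Its phenol ring carries a MOM ether at C7 and a nitrile at C5, which makes that ring hard to oxidise and later becomes the acrylic acid.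

Key step: step 12

Remark: compounds 1, 2, 11, 14 and 24 are taken as commercial; the C5 carbon is carried as a nitrile because it deactivates the phenol ring strongly, is inert to LiBH4 and is one reduction away from the aldehyde.

Step 1
Reactants: 1 3,4-dihydroxybenzonitrile; 2 allyl bromide
Product: 3 3-hydroxy-4-(prop-2-en-1-yloxy)benzonitrile
Conditions: 2 (1.05 equiv), NaHCO3, DMF, 40 °C
Reagents that add atoms: none
Why: Williamson etherification in which the weak base ionises only the hydroxyl para to the nitrile (the more acidic one, its anion being delocalised into the cyano group), so that one equivalent of 2 should alkylate O4 selectively.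

Step 2
Reactants: 3 3-hydroxy-4-(prop-2-en-1-yloxy)benzonitrile
Product: 4 3-(methoxymethoxy)-4-(prop-2-en-1-yloxy)benzonitrile
Conditions: MOMCl, iPr2NEt, CH2Cl2, 0 °C to rt
Reagents that add atoms: chloromethyl methyl ether (MOMCl), COCCl
Why: Base-mediated O-alkylation (methoxymethyl ether formation) of the one remaining phenol, giving an acetal that is stable to all later basic, reductive and oxidative steps and that caps the catechol so that it cannot be oxidised to an ortho-quinone in step 12.

Step 3
Reactants: 4 3-(methoxymethoxy)-4-(prop-2-en-1-yloxy)benzonitrile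
Product: 6 4-hydroxy-3-(methoxymethoxy)-5-(prop-2-en-1-yl)benzonitrile, via ortho-dienone 5 (not isolated)
Conditions: PhNEt2, 190 °C
Reagents that add atoms: none
Why: Aromatic Claisen rearrangement, a [3,3]-sigmatropic shift of the allyl group to the only unsubstituted ortho carbon (the other ortho position carries the OMOM group and the para position the nitrile), followed by tautomerisation of dienone 5 to the phenol.

Step 4
Reactants: 6 4-hydroxy-3-(methoxymethoxy)-5-(prop-2-en-1-yl)benzonitrile
Product: 7 4-(benzyloxy)-3-(methoxymethoxy)-5-(prop-2-en-1-yl)benzonitrile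
Conditions: BnBr, K2CO3, DMF, 50 °C
Reagents that add atoms: benzyl bromide, BrCc1ccccc1
Why: Williamson benzylation of the hindered but acidic phenol, needed so that the arylacetic acid made next cannot lactonise and the enolate of step 8 meets no acidic OH.

Step 5
Reactants: 7 4-(benzyloxy)-3-(methoxymethoxy)-5-(prop-2-en-1-yl)benzonitrile
Product: 9 4-(benzyloxy)-3-(methoxymethoxy)-5-(2-oxoethyl)benzonitrile, via diol 8 (not isolated)
Conditions: OsO4 (cat.), NaIO4, 2,6-lutidine, dioxane/H2O, rt
Reagents that add atoms: osmium tetroxide, O=[Os](=O)(=O)=O; sodium periodate, [Na+].[O-]I(=O)(=O)=O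
Why: Lemieux–Johnson oxidation (OsO4 dihydroxylation of the terminal alkene and periodate cleavage of diol 8), buffered by 2,6-lutidine so that the acetal survives and the enolisable arylacetaldehyde is not oxidised further.

Step 6
Reactants: 9 4-(benzyloxy)-3-(methoxymethoxy)-5-(2-oxoethyl)benzonitrile
Product: 10 [2-(benzyloxy)-5-cyano-3-(methoxymethoxy)phenyl]acetic acid
Conditions: NaClO2, NaH2PO4, 2-methyl-2-butene, t-BuOH/H2O, rt
Reagents that add atoms: sodium chlorite, [Na+].[O-]Cl=O
Why: Pinnick oxidation, which takes the aldehyde to the acid under buffered conditions without touching the nitrile, the ethers or the benzylic position.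

Step 7
Reactants: 10 [2-(benzyloxy)-5-cyano-3-(methoxymethoxy)phenyl]acetic acid; 11 (4S)-4-benzyl-1,3-oxazolidin-2-one
Product: 13 (4S)-4-benzyl-3-{[2-(benzyloxy)-5-cyano-3-(methoxymethoxy)phenyl]acetyl}-1,3-oxazolidin-2-one, via mixed pivalic anhydride 12 (not isolated)
Conditions: PivCl, Et3N, THF, −20 °C; then 11, LiCl, rt
Reagents that add atoms: none
Why: N-Acylation of the Evans auxiliary through the mixed anhydride 12 under the mild LiCl/Et3N protocol, the oxazolidinone attacking the less hindered arylacetyl carbonyl.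

Step 8
Reactants: 13 (4S)-4-benzyl-3-{[2-(benzyloxy)-5-cyano-3-(methoxymethoxy)phenyl]acetyl}-1,3-oxazolidin-2-one; 14 4-(bromomethyl)-1,2-dimethoxybenzene
Product: 16 (4S)-4-benzyl-3-[(2S)-2-[2-(benzyloxy)-5-cyano-3-(methoxymethoxy)phenyl]-3-(3,4-dimethoxyphenyl)propanoyl]-1,3-oxazolidin-2-one, via sodium Z-enolate 15 (not isolated)
Conditions: NaN(SiMe3)2, THF, −78 °C; then 14, −78 to −40 °C
Reagents that add atoms: none
Why: Evans asymmetric alkylation, in which the chelated sodium Z-enolate 15 is attacked by the reactive benzylic bromide on the face opposite the C4 benzyl group of the auxiliary, setting the new stereocentre (the later C3) as S, with the minor diastereomer removable by chromatography or crystallisation.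

Step 9
Reactants: 16 (4S)-4-benzyl-3-[(2S)-2-[2-(benzyloxy)-5-cyano-3-(methoxymethoxy)phenyl]-3-(3,4-dimethoxyphenyl)propanoyl]-1,3-oxazolidin-2-one
Product: 17 4-(benzyloxy)-3-[(2S)-1-(3,4-dimethoxyphenyl)-3-hydroxypropan-2-yl]-5-(methoxymethoxy)benzonitrile
Conditions: LiBH4, MeOH (1 equiv), THF, 0 °C
Reagents that add atoms: none
Why: Reductive removal of the auxiliary with LiBH4, which reduces the activated exocyclic imide carbonyl to the primary alcohol without epimerisation and leaves the nitrile untouched.

Step 10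
Reactants: 17 4-(benzyloxy)-3-[(2S)-1-(3,4-dimethoxyphenyl)-3-hydroxypropan-2-yl]-5-(methoxymethoxy)benzonitrile
Product: 18 4-(benzyloxy)-3-[(2S)-1-(3,4-dimethoxyphenyl)-3-(triisopropylsilyloxy)propan-2-yl]-5-(methoxymethoxy)benzonitrile
Conditions: TIPSCl, imidazole, DMF, rt
Reagents that add atoms: triisopropylsilyl chloride, CC(C)[Si](Cl)(C(C)C)C(C)C
Why: Silylation of the primary alcohol, giving a bulky ether that should withstand hydrogenolysis and electrolysis and that enlarges the C3 substituent directing the ring closure.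

Step 11
Reactants: 18 4-(benzyloxy)-3-[(2S)-1-(3,4-dimethoxyphenyl)-3-(triisopropylsilyloxy)propan-2-yl]-5-(methoxymethoxy)benzonitrile
Product: 19 3-[(2S)-1-(3,4-dimethoxyphenyl)-3-(triisopropylsilyloxy)propan-2-yl]-4-hydroxy-5-(methoxymethoxy)benzonitrile
Conditions: H2 (1 atm), Pd/C (10%), EtOAc, rt
Reagents that add atoms: none
Why: Hydrogenolysis of the benzyl aryl ether over palladium, which under neutral conditions at atmospheric pressure should spare the aryl nitrile, the acetal and the silyl ether and free the C7a hydroxyl.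

Step 12
Reactants: 19 3-[(2S)-1-(3,4-dimethoxyphenyl)-3-(triisopropylsilyloxy)propan-2-yl]-4-hydroxy-5-(methoxymethoxy)benzonitrile
Product: 21 (2R,3S)-2-(3,4-dimethoxyphenyl)-7-(methoxymethoxy)-3-[(triisopropylsilyloxy)methyl]-2,3-dihydro-1-benzofuran-5-carbonitrile, via benzylic cation 20 (not isolated)
Conditions: graphite anode, Pt cathode, undivided cell, constant current, 2.0–2.2 F/mol, nBu4NBF4, HFIP/CH2Cl2 (1:4), rt
Reagents that add atoms: none
Why: Electron transfer at the anode should take place at the 1,2-dimethoxyarene, whose radical cation loses the C2 proton and a second electron to give the para-methoxy-stabilised benzylic cation 20, which the C7a hydroxyl captures with loss of a proton while HFIP is reduced to H2 at the cathode. The closest known reaction type is the anodic or quinone-mediated oxidation of benzylic C–H bonds of alkoxyarenes with trapping of the cation by an internal hydroxyl or carboxyl group, as in electrochemical benzylic etherification and lactonisation. The dihydrofuran ring closes in the 5-exo-trig mode, the oxygen adding to C2 of the quinoid cation whose π-bond to the aryl ring lies outside the new ring. C2 is the new stereocentre and is controlled by C3: the cation is planar and the oxygen should add on the face that places the aryl group anti to the CH2OTIPS arm, giving the trans (2R,3S) isomer, which is also the more stable one. The step needs oxidation of the dimethoxyphenyl ring in preference to the phenol ring and to the product; the para nitrile and the MOM-capped C7 oxygen of 19 secure the first, and a charge limit near two faradays per mole with a stop short of full conversion secures the second.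

Step 13
Reactants: 21 (2R,3S)-2-(3,4-dimethoxyphenyl)-7-(methoxymethoxy)-3-[(triisopropylsilyloxy)methyl]-2,3-dihydro-1-benzofuran-5-carbonitrile
Product: 23 (2R,3S)-2-(3,4-dimethoxyphenyl)-7-(methoxymethoxy)-3-[(triisopropylsilyloxy)methyl]-2,3-dihydro-1-benzofuran-5-carbaldehyde, via N-aluminio aldimine 22 (not isolated)
Conditions: iBu2AlH, CH2Cl2, −78 °C; then aq. potassium sodium tartrate, then 1 M aq. HCl, 0 °C
Reagents that add atoms: water, O
Why: Half-reduction of the aryl nitrile by one hydride from iBu2AlH gives the aldimine 22, which resists further reduction at low temperature and is hydrolysed to the aldehyde on work-up.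

Step 14
Reactants: 23 (2R,3S)-2-(3,4-dimethoxyphenyl)-7-(methoxymethoxy)-3-[(triisopropylsilyloxy)methyl]-2,3-dihydro-1-benzofuran-5-carbaldehyde; 24 malonic acid
Product: 26 (2E)-3-[(2R,3S)-2-(3,4-dimethoxyphenyl)-7-(methoxymethoxy)-3-[(triisopropylsilyloxy)methyl]-2,3-dihydro-1-benzofuran-5-yl]prop-2-enoic acid, via arylidenemalonic acid 25 (not isolated)
Conditions: 24, pyridine, piperidine (cat.), 90 °C
Reagents that add atoms: none
Why: Knoevenagel–Doebner condensation, in which the arylidenemalonic acid 25 loses CO2 in hot pyridine to give the E-configured acrylic acid while the basic medium leaves both protecting groups and both stereocentres alone.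

Step 15
Reactants: 26 (2E)-3-[(2R,3S)-2-(3,4-dimethoxyphenyl)-7-(methoxymethoxy)-3-[(triisopropylsilyloxy)methyl]-2,3-dihydro-1-benzofuran-5-yl]prop-2-enoic acid
Product: 27 (2E)-3-[(2R,3S)-2-(3,4-dimethoxyphenyl)-7-hydroxy-3-(hydroxymethyl)-2,3-dihydro-1-benzofuran-5-yl]prop-2-enoic acid
Conditions: 3 M aq. HCl, THF, 40 °C
Reagents that add atoms: none
Why: Acid-catalysed hydrolysis of the aryl methoxymethyl acetal and of the primary silyl ether in one operation, in which C3 is not involved and any reversible ionisation at C2 can only return the more stable trans ring.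

Compound list

1 | 3,4-dihydroxybenzonitrile | N#Cc1ccc(O)c(O)c1 | starting material
2 | allyl bromide (3-bromoprop-1-ene) | C=CCBr | starting material
3 | 3-hydroxy-4-(prop-2-en-1-yloxy)benzonitrile | C=CCOc1ccc(C#N)cc1O | intermediate
4 | 3-(methoxymethoxy)-4-(prop-2-en-1-yloxy)benzonitrile | C=CCOc1ccc(C#N)cc1OCOC | intermediate
5 | 5-(methoxymethoxy)-4-oxo-3-(prop-2-en-1-yl)cyclohexa-1,5-diene-1-carbonitrile (ortho-dienone, racemic) | O=C1C(CC=C)C=C(C#N)C=C1OCOC | intermediate (not isolated)
6 | 4-hydroxy-3-(methoxymethoxy)-5-(prop-2-en-1-yl)benzonitrile | C=CCc1cc(C#N)cc(OCOC)c1O | intermediate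
7 | 4-(benzyloxy)-3-(methoxymethoxy)-5-(prop-2-en-1-yl)benzonitrile | C=CCc1cc(C#N)cc(OCOC)c1OCc1ccccc1 | intermediate
8 | 4-(benzyloxy)-3-(2,3-dihydroxypropyl)-5-(methoxymethoxy)benzonitrile (diol, racemic) | OCC(O)Cc1cc(C#N)cc(OCOC)c1OCc1ccccc1 | intermediate (not isolated)
9 | 4-(benzyloxy)-3-(methoxymethoxy)-5-(2-oxoethyl)benzonitrile | O=CCc1cc(C#N)cc(OCOC)c1OCc1ccccc1 | intermediate
10 | [2-(benzyloxy)-5-cyano-3-(methoxymethoxy)phenyl]acetic acid | OC(=O)Cc1cc(C#N)cc(OCOC)c1OCc1ccccc1 | intermediate
11 | (4S)-4-benzyl-1,3-oxazolidin-2-one | O=C1N[C@@H](Cc2ccccc2)CO1 | starting material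
12 | [2-(benzyloxy)-5-cyano-3-(methoxymethoxy)phenyl]acetic 2,2-dimethylpropanoic anhydride | CC(C)(C)C(=O)OC(=O)Cc1cc(C#N)cc(OCOC)c1OCc1ccccc1 | intermediate (not isolated)
13 | (4S)-4-benzyl-3-{[2-(benzyloxy)-5-cyano-3-(methoxymethoxy)phenyl]acetyl}-1,3-oxazolidin-2-one | O=C(Cc1cc(C#N)cc(OCOC)c1OCc1ccccc1)N1[C@@H](Cc2ccccc2)COC1=O | intermediate
14 | 4-(bromomethyl)-1,2-dimethoxybenzene (3,4-dimethoxybenzyl bromide) | COc1ccc(CBr)cc1OC | starting material
15 | sodium (Z)-enolate of 13 (O and aryl cis) | [Na+].[O-]/C(=C\c1cc(C#N)cc(OCOC)c1OCc1ccccc1)N1[C@@H](Cc2ccccc2)COC1=O | intermediate (not isolated)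
16 | (4S)-4-benzyl-3-[(2S)-2-[2-(benzyloxy)-5-cyano-3-(methoxymethoxy)phenyl]-3-(3,4-dimethoxyphenyl)propanoyl]-1,3-oxazolidin-2-one | COc1ccc(C[C@H](C(=O)N2[C@@H](Cc3ccccc3)COC2=O)c2cc(C#N)cc(OCOC)c2OCc2ccccc2)cc1OC | intermediate
17 | 4-(benzyloxy)-3-[(2S)-1-(3,4-dimethoxyphenyl)-3-hydroxypropan-2-yl]-5-(methoxymethoxy)benzonitrile | COc1ccc(C[C@H](CO)c2cc(C#N)cc(OCOC)c2OCc2ccccc2)cc1OC | intermediate
18 | 4-(benzyloxy)-3-[(2S)-1-(3,4-dimethoxyphenyl)-3-(triisopropylsilyloxy)propan-2-yl]-5-(methoxymethoxy)benzonitrile | COc1ccc(C[C@H](CO[Si](C(C)C)(C(C)C)C(C)C)c2cc(C#N)cc(OCOC)c2OCc2ccccc2)cc1OC | intermediate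
19 | 3-[(2S)-1-(3,4-dimethoxyphenyl)-3-(triisopropylsilyloxy)propan-2-yl]-4-hydroxy-5-(methoxymethoxy)benzonitrile | COc1ccc(C[C@H](CO[Si](C(C)C)(C(C)C)C(C)C)c2cc(C#N)cc(OCOC)c2O)cc1OC | intermediate
20 | benzylic cation at C2 of 19 (para-methoxy-stabilised, C3 unchanged) | COc1ccc([CH+][C@H](CO[Si](C(C)C)(C(C)C)C(C)C)c2cc(C#N)cc(OCOC)c2O)cc1OC | intermediate (not isolated)
21 | (2R,3S)-2-(3,4-dimethoxyphenyl)-7-(methoxymethoxy)-3-[(triisopropylsilyloxy)methyl]-2,3-dihydro-1-benzofuran-5-carbonitrile (trans) | COc1ccc([C@@H]2Oc3c(OCOC)cc(C#N)cc3[C@H]2CO[Si](C(C)C)(C(C)C)C(C)C)cc1OC | intermediate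
22 | N-(diisobutylaluminio)aldimine of 23 | COc1ccc([C@@H]2Oc3c(OCOC)cc(C=N[Al](CC(C)C)CC(C)C)cc3[C@H]2CO[Si](C(C)C)(C(C)C)C(C)C)cc1OC | intermediate (not isolated)
23 | (2R,3S)-2-(3,4-dimethoxyphenyl)-7-(methoxymethoxy)-3-[(triisopropylsilyloxy)methyl]-2,3-dihydro-1-benzofuran-5-carbaldehyde | COc1ccc([C@@H]2Oc3c(OCOC)cc(C=O)cc3[C@H]2CO[Si](C(C)C)(C(C)C)C(C)C)cc1OC | intermediate
24 | malonic acid (propanedioic acid) | OC(=O)CC(=O)O | starting material
25 | 2-{[(2R,3S)-2-(3,4-dimethoxyphenyl)-7-(methoxymethoxy)-3-[(triisopropylsilyloxy)methyl]-2,3-dihydro-1-benzofuran-5-yl]methylidene}propanedioic acid | COc1ccc([C@@H]2Oc3c(OCOC)cc(C=C(C(=O)O)C(=O)O)cc3[C@H]2CO[Si](C(C)C)(C(C)C)C(C)C)cc1OC | intermediate (not isolated)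
26 | (2E)-3-[(2R,3S)-2-(3,4-dimethoxyphenyl)-7-(methoxymethoxy)-3-[(triisopropylsilyloxy)methyl]-2,3-dihydro-1-benzofuran-5-yl]prop-2-enoic acid | COc1ccc([C@@H]2Oc3c(OCOC)cc(/C=C/C(=O)O)cc3[C@H]2CO[Si](C(C)C)(C(C)C)C(C)C)cc1OC | intermediate
27 | (2E)-3-[(2R,3S)-2-(3,4-dimethoxyphenyl)-7-hydroxy-3-(hydroxymethyl)-2,3-dihydro-1-benzofuran-5-yl]prop-2-enoic acid | COc1ccc([C@@H]2Oc3c(O)cc(/C=C/C(=O)O)cc3[C@H]2CO)cc1OC | target

Total step count: 15. Longest linear sequence: 15 steps (1 to 27).

Steps most likely to fail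

Step 12. Electron transfer may occur from the phenol ring instead of the dimethoxyarene. The product may be oxidised further at its C2–H bond, since it is a benzylic ether and no harder to oxidise than 19, leading on to aromatisation or ring opening. The cation may also close on both faces. The fallback reaches the same cation by ionisation of a benzylic alcohol instead of by oxidation. It sets out from acid 10. The mixed anhydride 12 is made as in step 7 and is taken up by (4R)-4-benzyl-1,3-oxazolidin-2-one (LiCl, Et3N) to give the imide F1. Bu2BOTf and iPr2NEt (CH2Cl2, −78 °C) should give the boron Z-enolate F2, which adds to 3,4-dimethoxybenzaldehyde in an Evans syn-aldol reaction to give the adduct F3. The boron aldol uses the enolate face opposite to that of the sodium enolate alkylation, so the R auxiliary is needed for the same C3 configuration. LiBH4 (THF, 0 °C) reduces F3 to the 1,3-diol F4, and TIPSCl with imidazole silylates only the primary hydroxyl to give the silyl ether F5. Hydrogenolysis (H2, Pd/C, EtOAc, neutral) frees the phenol F6. Catalytic camphorsulfonic acid (CH2Cl2, 0 °C) then ionises the benzylic alcohol to cation 20, which closes to 21, where the route is rejoined.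

Step 8. Alkylation of the stabilised, hindered arylacetyl enolate may stay incomplete, the acidic α-aryl centre may epimerise under excess base, and facial selectivity may erode. The fallback sets the C3 centre by catalytic asymmetric hydrogenation in place of auxiliary control. It sets out from acid 10. Perkin condensation with 3,4-dimethoxybenzaldehyde (Ac2O, Et3N, 110 °C) should give the E-configured 2,3-diarylacrylic acid F7. Hydrogenation over Ru(OAc)2(BINAP) (H2, MeOH), with the BINAP antipode chosen so that the S acid forms, should give the 2,3-diarylpropanoic acid F8, whose enantiomeric purity can be raised by crystallisation of an amine salt. BH3·SMe2 (THF, 0 °C) reduces the acid in the presence of the nitrile to alcohol 17, where the route is rejoined.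

Step 15. Slow cleavage of the robust silyl ether may force long exposure to acid, during which the benzylic O1–C2 bond can ionise and the liberated formaldehyde can attack the electron-rich rings. Mixtures of partly unmasked polar acids would also be hard to separate. The fallback moves the unmasking in front of the chain extension, so that the last step is a condensation. It sets out from aldehyde 23. Aqueous HCl in THF removes both groups to give the hydroxy aldehyde F9, a neutral compound that can be purified by chromatography and resubjected if cleavage is incomplete. Knoevenagel–Doebner condensation of F9 with malonic acid 24 (pyridine, piperidine, 90 °C), which tolerates free phenols and alcohols, then passes through the arylidenemalonic acid F10 and should give the target 27 directly.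

Further compounds

F1 | step 12 | (4R)-4-benzyl-3-{[2-(benzyloxy)-5-cyano-3-(methoxymethoxy)phenyl]acetyl}-1,3-oxazolidin-2-one | O=C(Cc1cc(C#N)cc(OCOC)c1OCc1ccccc1)N1[C@H](Cc2ccccc2)COC1=O
F2 | step 12 | dibutylboron (Z)-enolate of F1 | CCCCB(CCCC)O/C(=C\c1cc(C#N)cc(OCOC)c1OCc1ccccc1)N1[C@H](Cc2ccccc2)COC1=O
F3 | step 12 | (4R)-4-benzyl-3-[(2R,3R)-2-[2-(benzyloxy)-5-cyano-3-(methoxymethoxy)phenyl]-3-(3,4-dimethoxyphenyl)-3-hydroxypropanoyl]-1,3-oxazolidin-2-one (syn-aldol adduct) | COc1ccc([C@H](O)[C@H](C(=O)N2[C@H](Cc3ccccc3)COC2=O)c2cc(C#N)cc(OCOC)c2OCc2ccccc2)cc1OC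
F4 | step 12 | 4-(benzyloxy)-3-[(1R,2S)-1-(3,4-dimethoxyphenyl)-1,3-dihydroxypropan-2-yl]-5-(methoxymethoxy)benzonitrile | COc1ccc([C@H](O)[C@H](CO)c2cc(C#N)cc(OCOC)c2OCc2ccccc2)cc1OC
F5 | step 12 | 4-(benzyloxy)-3-[(1R,2S)-1-(3,4-dimethoxyphenyl)-1-hydroxy-3-(triisopropylsilyloxy)propan-2-yl]-5-(methoxymethoxy)benzonitrile | COc1ccc([C@H](O)[C@H](CO[Si](C(C)C)(C(C)C)C(C)C)c2cc(C#N)cc(OCOC)c2OCc2ccccc2)cc1OC
F6 | step 12 | 3-[(1R,2S)-1-(3,4-dimethoxyphenyl)-1-hydroxy-3-(triisopropylsilyloxy)propan-2-yl]-4-hydroxy-5-(methoxymethoxy)benzonitrile | COc1ccc([C@H](O)[C@H](CO[Si](C(C)C)(C(C)C)C(C)C)c2cc(C#N)cc(OCOC)c2O)cc1OC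
F7 | step 8 | (2E)-2-[2-(benzyloxy)-5-cyano-3-(methoxymethoxy)phenyl]-3-(3,4-dimethoxyphenyl)prop-2-enoic acid | COc1ccc(/C=C(/C(=O)O)c2cc(C#N)cc(OCOC)c2OCc2ccccc2)cc1OC
F8 | step 8 | (2S)-2-[2-(benzyloxy)-5-cyano-3-(methoxymethoxy)phenyl]-3-(3,4-dimethoxyphenyl)propanoic acid | COc1ccc(C[C@H](C(=O)O)c2cc(C#N)cc(OCOC)c2OCc2ccccc2)cc1OC
F9 | step 15 | (2R,3S)-2-(3,4-dimethoxyphenyl)-7-hydroxy-3-(hydroxymethyl)-2,3-dihydro-1-benzofuran-5-carbaldehyde | COc1ccc([C@@H]2Oc3c(O)cc(C=O)cc3[C@H]2CO)cc1OC
F10 | step 15 | 2-{[(2R,3S)-2-(3,4-dimethoxyphenyl)-7-hydroxy-3-(hydroxymethyl)-2,3-dihydro-1-benzofuran-5-yl]methylidene}propanedioic acid | COc1ccc([C@@H]2Oc3c(O)cc(C=C(C(=O)O)C(=O)O)cc3[C@H]2CO)cc1OC
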